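The target is cut at C4–C5. C5, the ether carbon of the bridging oxolane, is an allylic carbinol carbon next to the exocyclic C4=C15 alkene inside the ten-membered carbocycle, which is the retron of a 2-bromoalkene adding to an aldehyde. One chromium-mediated step therefore forms C4–C5, closes the carbocycle onto the preformed trans-disubstituted α-methylene-γ-lactone and sets C5. Its precursor is an open chain hung on that lactone: the C5 aldehyde on C6 and, on C7, the C8 tiglate chain that ends in the C2 dimethyl ketal and the C4 vinyl bromide. The chain is joined to the lactone convergently by one asymmetric allyl transfer that forms C8–C9.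

Key step: step 13

Assumption: germacrane numbering is used (carbocycle C1–C10, lactone O6–C12–C11(=C13)–C7, methylenes C14 on C10 and C15 on C4); the target is read as 2S,5S,6S,7R,8S, and the C2 hemiketal configuration is taken as the only one the C2–O–C5 bridge allows, so it is set under thermodynamic control in the last step.

Step 1
Reactants: 1 (S)-5-(hydroxymethyl)furan-2(5H)-one
Product: 2 (S)-5-[(tert-butyldimethylsilyloxy)methyl]furan-2(5H)-one
Conditions: TBSCl, imidazole, CH2Cl2, 0 °C to rt
Reagents that add atoms: tert-butyldimethylsilyl chloride, CC(C)(C)[Si](C)(C)Cl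
Why: Imidazole-promoted silylation of the primary alcohol touches no stereocentre and installs the bulky group that shields one face of the butenolide in step 2.

Step 2
Reactants: 2 (S)-5-[(tert-butyldimethylsilyloxy)methyl]furan-2(5H)-one
Product: 3 (4R,5S)-5-[(tert-butyldimethylsilyloxy)methyl]-4-(hydroxymethyl)oxolan-2-one
Conditions: benzophenone (cat.), MeOH, hν (350 nm, Pyrex), N2, rt
Reagents that add atoms: methanol, CO
Why: Photosensitised radical conjugate addition (triplet benzophenone abstracts hydrogen from methanol and the hydroxymethyl radical adds to C7 of the butenolide) should occur anti to the C6 silyloxymethyl group, which sets C7 trans to C5 and brings in C8.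

Step 3
Reactants: 3 (4R,5S)-5-[(tert-butyldimethylsilyloxy)methyl]-4-(hydroxymethyl)oxolan-2-one
Product: 4 (2S,3S)-2-[(tert-butyldimethylsilyloxy)methyl]-5-oxooxolane-3-carbaldehyde
Conditions: Dess–Martin periodinane, CH2Cl2, 0 °C to rt; used crude
Reagents that add atoms: none
Why: Dess–Martin oxidation of the primary alcohol is base-free, which matters because the β-formyl lactone could epimerise at C7 or eliminate the C6 carboxylate with amine bases.

Step 4
Reactants: 5 p-toluenesulfonylmethyl isocyanide (TosMIC); 6 2,3-dibromoprop-1-ene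
Product: 7 2-bromo-4-isocyano-4-tosylbut-1-ene (racemic)
Conditions: 30% aq. NaOH, CH2Cl2, n-Bu4NI (cat.), 0 °C; 5 in slight excess
Reagents that add atoms: none
Why: Phase-transfer monoalkylation of TosMIC (SN2 of the sulfonyl- and isocyano-stabilised carbanion at the allylic bromide) introduces C2 as a formyl dianion equivalent under a base mild enough to leave the vinyl bromide alone.

Step 5
Reactants: 7 2-bromo-4-isocyano-4-tosylbut-1-ene; 8 3-chloro-2-(chloromethyl)prop-1-ene
Product: 9 2-bromo-6-(chloromethyl)-4-isocyano-4-tosylhepta-1,6-diene (racemic)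
Conditions: NaH, DMSO–Et2O, 0 °C to rt; anion of 7 added to 8 (4 equiv)
Reagents that add atoms: none
Why: The second TosMIC alkylation (SN2 at one chloride of the symmetrical dichloride held in excess) gives a carbon without acidic hydrogen, so the remaining allylic chloride, the future C9 handle, cannot be attacked intramolecularly.

Step 6
Reactants: 9 2-bromo-6-(chloromethyl)-4-isocyano-4-tosylhepta-1,6-diene
Product: 10 2-bromo-6-(chloromethyl)hepta-1,6-dien-4-one
Conditions: conc. aq. HCl, Et2O–CH2Cl2, 0 °C, 15 min
Reagents that add atoms: water, O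
Why: Acid hydrolysis of a dialkylated TosMIC (hydration of the isocyanide, loss of sulfinate, hydrolysis of the N-formyl imine) is the standard unmasking to a ketone and is brief enough at 0 °C that the two β,γ-alkenes should not move into conjugation.

Step 7
Reactants: 10 2-bromo-6-(chloromethyl)hepta-1,6-dien-4-one
Product: 11 2-bromo-6-(chloromethyl)-4,4-dimethoxyhepta-1,6-diene
Conditions: HC(OMe)3, MeOH, PPTS (cat.), rt; Et3N quench; from here on work-ups at pH ≥ 7 and Et3N-washed silica
Reagents that add atoms: trimethyl orthoformate, COC(OC)OC; methanol, CO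
Why: Acid-catalysed ketalisation driven by the orthoformate as water scavenger blocks enolisation of the doubly β,γ-unsaturated ketone and gives a C2 mask that the mildest aqueous acid removes at the end.

Step 8
Reactants: 4 (2S,3S)-2-[(tert-butyldimethylsilyloxy)methyl]-5-oxooxolane-3-carbaldehyde; 11 2-bromo-6-(chloromethyl)-4,4-dimethoxyhepta-1,6-diene
Product: 13 C8 trimethylsilyl ether of the C8–C9 coupled lactone (trans-lactone; 8S; C5 OTBS; C11 still CH2), via allylchromium dichloride 12 (not isolated)
Conditions: CrCl2 (10 mol %, nickel-free), chiral tridentate 1,8-bis(4-isopropyloxazolin-2-yl)carbazole ligand (12 mol %, antipode chosen for Si-face delivery), Mn powder, Me3SiCl, i-Pr2NEt (cat.), THF, rt; aq. NaHCO3 work-up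
Reagents that add atoms: chlorotrimethylsilane, C[Si](C)(C)Cl
Why: Catalytic asymmetric Nozaki–Hiyama allylation, in which divalent chromium turns the allylic chloride into allylchromium 12 that adds to the aldehyde through a closed six-membered transition state while Mn and Me3SiCl turn the metal over and leave O8 silylated; the ligand directs attack to the Si face of C8=O (8S), the Felkin–Anh preference with C6 as the large group points the same way, the 2-substituted allyl unit has equivalent termini, and without nickel the vinyl bromide is inert.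

Step 9
Reactants: 13 C8 trimethylsilyl ether of the C8–C9 coupled lactone
Product: 17 α-methylene lactone C8 alcohol (8S; C5 OTBS), via C11 dimethylaminomethyl lactone 14 (not isolated), via C11 trimethylammoniomethyl iodide 15 (not isolated), via C8 trimethylsilyl ether 16 (not isolated)
Conditions: LiHMDS, THF, −78 °C; CH2=NMe2+ I−, −78 °C to rt; MeI, CH2Cl2, rt; sat. aq. NaHCO3, rt; then n-Bu4NF/AcOH (1.05 equiv), THF, −20 °C
Reagents that add atoms: Eschenmoser's salt (dimethyl(methylidene)ammonium iodide), C=[N+](C)C.[I-]
Why: Lactone α-methylenation by the Mannich route (enolate aminomethylation, N-methylation, Hofmann-type elimination that can only give the exocyclic C11=C13 alkene) is run on the C8 silyl ether so that no alkoxide can attack the lactone carbonyl, and buffered fluoride then cleaves the labile trimethylsilyl ether while the primary TBS ether stays.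

Step 10
Reactants: 17 α-methylene lactone C8 alcohol; 18 tiglic acid
Product: 20 C8 tiglate (C5 OTBS), via tiglic 2,4,6-trichlorobenzoic anhydride 19 (not isolated)
Conditions: 2,4,6-trichlorobenzoyl chloride, Et3N, toluene, rt; then 17, DMAP, rt to 40 °C
Reagents that add atoms: none
Why: Yamaguchi esterification through mixed anhydride 19 acylates the hindered secondary alcohol with retention at C8 and without a base strong enough to open the lactone or move the tiglate double bond.

Step 11
Reactants: 20 C8 tiglate (C5 OTBS)
Product: 21 C8 tiglate C5 primary alcohol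
Conditions: n-Bu4NF, AcOH, THF, 0 °C to rt
Reagents that add atoms: none
Why: Acetic acid-buffered fluoride desilylation frees the C5 alcohol while the acid-labile dimethyl ketal and the base-sensitive tiglate and α-methylene lactone survive.

Step 12
Reactants: 21 C8 tiglate C5 primary alcohol
Product: 22 lactone C5 aldehyde carrying the C2 dimethyl ketal and the C4 vinyl bromide
Conditions: Dess–Martin periodinane, pyridine, CH2Cl2, 0 °C to rt; used crude
Reagents that add atoms: none
Why: Pyridine-buffered Dess–Martin oxidation gives the α-acyloxy aldehyde without acid (ketal) or strong base (epimerisation at C6).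

Step 13
Reactants: 22 lactone C5 aldehyde carrying the C2 dimethyl ketal and the C4 vinyl bromide
Product: 24 ten-membered C5 carbinol (5S; C2 dimethyl ketal), via C4 vinylchromium dichloride 23 (not isolated)
Conditions: CrCl2 (10 equiv), NiCl2 (0.1 equiv), DMSO–THF, rt, slow addition of 22 to 2 mM; aq. sodium serinate work-up (pH 8)
Reagents that add atoms: none
Why: Nozaki–Hiyama–Kishi reaction: zerovalent nickel, generated from NiCl2 by divalent chromium, inserts into the C4–Br bond and hands the vinyl group to trivalent chromium, and the resulting vinylchromium 23 adds to the C5 aldehyde. The closest known reaction type is the intramolecular vinyl halide–aldehyde NHK closure of medium and large carbocycles. The ten-membered ring closes in a 10-exo-trig carbonyl addition, favoured by the trans placement of the aldehyde and the C7 chain on the lactone, by the gem-dimethoxy carbon C2 in the middle of the tether and by slow addition to about 2 mM. The new stereocentre C5 is under substrate control: in the dipole-minimised (Cornforth) rotamer, with C5=O pointing away from the C6–O bond and no chelation in DMSO, only the carbonyl face flanked by C7 should be within reach of a C4 nucleophile tied to C7 through the six-atom tether, and attack there gives the 5,6-syn (5S) alcohol. The step needs aldehyde-only addition and closure over oligomerisation; the first is secured by the low basicity of the organochromium, which leaves the lactone, the tiglate, the ketal and the α-methylene unit alone, the second by dilution and the preorganised chain. The exocyclic C4=C15 alkene is carried in intact and ends up next to the new carbinol.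

Step 14
Reactants: 24 ten-membered C5 carbinol (5S; C2 dimethyl ketal)
Product: 26 target CNP0307443.2, via bridged C2 methyl ketal 25 (not isolated)
Conditions: PPTS (cat.), acetone–H2O (10:1), rt
Reagents that add atoms: water, O
Why: Acetal hydrolysis with neighbouring-group trapping: mild acid ionises the dimethyl ketal, the C5 hydroxyl captures the oxocarbenium ion in a 5-exo closure to 25, and hydrolysis of the remaining methoxy group gives the hemiketal, whose C2 configuration (2S) is fixed by the one-oxygen bridge to C5.

Compound list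
1 | (S)-5-(hydroxymethyl)furan-2(5H)-one | OC[C@H]1OC(=O)C=C1 | starting material
2 | (S)-5-[(tert-butyldimethylsilyloxy)methyl]furan-2(5H)-one | CC(C)(C)[Si](C)(C)OC[C@H]1OC(=O)C=C1 | intermediate
3 | (4R,5S)-5-[(tert-butyldimethylsilyloxy)methyl]-4-(hydroxymethyl)oxolan-2-one | OC[C@H]1CC(=O)O[C@@H]1CO[Si](C)(C)C(C)(C)C | intermediate
4 | (2S,3S)-2-[(tert-butyldimethylsilyloxy)methyl]-5-oxooxolane-3-carbaldehyde (C8 aldehyde, trans) | O=C[C@H]1CC(=O)O[C@@H]1CO[Si](C)(C)C(C)(C)C | intermediate
5 | p-toluenesulfonylmethyl isocyanide (TosMIC) | Cc1ccc(cc1)S(=O)(=O)C[N+]#[C-] | starting material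
6 | 2,3-dibromoprop-1-ene | C=C(Br)CBr | starting material
7 | 2-bromo-4-isocyano-4-tosylbut-1-ene (racemic) | Cc1ccc(cc1)S(=O)(=O)C(CC(Br)=C)[N+]#[C-] | intermediate
8 | 3-chloro-2-(chloromethyl)prop-1-ene | C=C(CCl)CCl | starting material
9 | 2-bromo-6-(chloromethyl)-4-isocyano-4-tosylhepta-1,6-diene (racemic) | Cc1ccc(cc1)S(=O)(=O)C(CC(Br)=C)(CC(=C)CCl)[N+]#[C-] | intermediate
10 | 2-bromo-6-(chloromethyl)hepta-1,6-dien-4-one | C=C(Br)CC(=O)CC(=C)CCl | intermediate
11 | 2-bromo-6-(chloromethyl)-4,4-dimethoxyhepta-1,6-diene (C9–C10(=C14)–C1–C2–C3–C4(=C15) unit) | C=C(Br)CC(OC)(OC)CC(=C)CCl | intermediate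
12 | (6-bromo-4,4-dimethoxy-2-methylidenehept-6-en-1-yl)chromium dichloride, chiral ligand omitted | Cl[Cr](Cl)CC(=C)CC(OC)(OC)CC(Br)=C | intermediate (not isolated)
13 | trans-lactone with CH2OTBS on C6 and, on C7, the (8S)-C8(OSiMe3)–C9H2–C10(=C14H2)–C1H2–C2(OMe)2–C3H2–C4(Br)=C15H2 chain | C=C(C[C@H](O[Si](C)(C)C)[C@H]1CC(=O)O[C@@H]1CO[Si](C)(C)C(C)(C)C)CC(OC)(OC)CC(Br)=C | intermediate
14 | 13 with CH2NMe2 on C11 (C11 epimers) | C=C(C[C@H](O[Si](C)(C)C)[C@H]1C(CN(C)C)C(=O)O[C@@H]1CO[Si](C)(C)C(C)(C)C)CC(OC)(OC)CC(Br)=C | intermediate (not isolated)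
15 | 13 with CH2NMe3+ I− on C11 | C=C(C[C@H](O[Si](C)(C)C)[C@H]1C(C[N+](C)(C)C)C(=O)O[C@@H]1CO[Si](C)(C)C(C)(C)C)CC(OC)(OC)CC(Br)=C.[I-] | intermediate (not isolated)
16 | 13 with C11=C13 methylene (C8 OSiMe3, C5 OTBS) | C=C(C[C@H](O[Si](C)(C)C)[C@H]1C(=C)C(=O)O[C@@H]1CO[Si](C)(C)C(C)(C)C)CC(OC)(OC)CC(Br)=C | intermediate (not isolated)
17 | α-methylene trans-lactone, (8S)-C8 alcohol, C5 OTBS, C2 dimethyl ketal, C4 vinyl bromide | C=C(C[C@H](O)[C@H]1C(=C)C(=O)O[C@@H]1CO[Si](C)(C)C(C)(C)C)CC(OC)(OC)CC(Br)=C | intermediate
18 | tiglic acid, (E)-2-methylbut-2-enoic acid | C/C=C(\C)C(=O)O | starting material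
19 | tiglic 2,4,6-trichlorobenzoic anhydride | C/C=C(\C)C(=O)OC(=O)c1c(Cl)cc(Cl)cc1Cl | intermediate (not isolated)
20 | 17 as its C8 tiglate (C5 OTBS) | C=C(C[C@H](OC(=O)/C(C)=C/C)[C@H]1C(=C)C(=O)O[C@@H]1CO[Si](C)(C)C(C)(C)C)CC(OC)(OC)CC(Br)=C | intermediate
21 | C8 tiglate with free C5 primary alcohol | C=C(C[C@H](OC(=O)/C(C)=C/C)[C@H]1C(=C)C(=O)O[C@@H]1CO)CC(OC)(OC)CC(Br)=C | intermediate
22 | lactone C5 aldehyde with C8 tiglate, C2 dimethyl ketal and C4 vinyl bromide (6S,7R,8S) | C=C(C[C@H](OC(=O)/C(C)=C/C)[C@H]1C(=C)C(=O)O[C@@H]1C=O)CC(OC)(OC)CC(Br)=C | intermediate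
23 | 22 with CrCl2 in place of Br on C4 | C=C(C[C@H](OC(=O)/C(C)=C/C)[C@H]1C(=C)C(=O)O[C@@H]1C=O)CC(OC)(OC)CC(=C)[Cr](Cl)Cl | intermediate (not isolated)
24 | ten-membered carbocycle, (5S)-C5 carbinol, C2 dimethyl ketal, C8 tiglate, trans-6,7-α-methylene lactone (5S,6S,7R,8S) | C=C1C[C@H](OC(=O)/C(C)=C/C)[C@H]2C(=C)C(=O)O[C@@H]2[C@@H](O)C(=C)CC(OC)(OC)C1 | intermediate
25 | C2 methyl ketal bridged C2–O–C5 (2S,5S,6S,7R,8S) | C=C1C[C@H](OC(=O)/C(C)=C/C)[C@H]2C(=C)C(=O)O[C@@H]2[C@H]2O[C@@](OC)(C1)CC2=C | intermediate (not isolated)
26 | CNP0307443.2, bridged C2 hemiketal (2S,5S,6S,7R,8S) | C=C1C[C@H](OC(=O)/C(C)=C/C)[C@H]2C(=C)C(=O)O[C@@H]2[C@H]2O[C@@](O)(C1)CC2=C | target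

Total step count: 14. Longest linear sequence: 11 steps (from 5 through steps 4–14); 10 steps from butenolide 1.

Steps most likely to fail

Step 13. The vinylchromium may be delivered to the hydrogen-flanked face of the C5 carbonyl, the face an untethered nucleophile prefers, so that closure gives mainly the 5R carbinol. The strain of the ten-membered ring may also slow closure enough for protonation of the vinylchromium to compete. The fallback sets out from 22 and returns at 24, and it sets C5 by reagent-controlled hydride delivery and not by the C–C bond formation. The closure is accepted with the wrong C5 configuration, giving the ten-membered 5R carbinol F1. This is oxidised before any contact with acid (Dess–Martin periodinane, pyridine, CH2Cl2) to the ten-membered C5 enone F2. F2 is reduced with catecholborane and the matching antipode of the 2-methyl-CBS-oxazaborolidine (Corey–Bakshi–Shibata reduction, toluene, −78 °C), a 1,2-reduction that should leave the α-methylene lactone and the esters alone, to give 24.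

Step 8. Facial discrimination in the addition to the α-branched, enolisable β-formyl lactone may be incomplete under chromium catalysis, or the aldehyde may epimerise at C7 during slow turnover. The fallback sets out from 11 and 4 and returns at 13, and it replaces the reducing organochromium addition by a chiral Lewis acid-catalysed allyl transfer from tin (Keck allylation). Chloride 11 is treated with Bu3SnLi (THF, −78 °C, inverse addition) to give tributyl(6-bromo-4,4-dimethoxy-2-methylidenehept-6-en-1-yl)stannane F3. F3 adds to 4 with (S)-BINOL and Ti(OiPr)4 (4 Å sieves, CH2Cl2, −20 °C; the antipode expected to deliver to the Si face) to give the free C8 alcohol F4. Me3SiCl and imidazole then give 13.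

Step 9. Aminomethylation of the hindered enolate may stall, or the C8 silyl ether may be lost under the basic conditions so that the freed alkoxide shifts the lactone from O6 to O8. The fallback sets out from 13 and returns at 16, and it is a base-free condensation followed by reduction. Compound 13 is heated with Bredereck's reagent (tert-butoxybis(dimethylamino)methane, toluene, 80 °C) to give the (E)-enamino lactone F5. Its vinylogous carbamate is reduced with i-Bu2AlH (THF, −78 °C) and loses dimethylamine on work-up to give 16; fluoride cleavage as in step 9 then gives 17.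

Further compounds
F1 | step 13 | ten-membered 5R carbinol, C5 epimer of 24 | C=C1C[C@H](OC(=O)/C(C)=C/C)[C@H]2C(=C)C(=O)O[C@@H]2[C@H](O)C(=C)CC(OC)(OC)C1
F2 | step 13 | ten-membered C5 ketone (enone with C4=C15), C2 dimethyl ketal | C=C1C[C@H](OC(=O)/C(C)=C/C)[C@H]2C(=C)C(=O)O[C@@H]2C(=O)C(=C)CC(OC)(OC)C1
F3 | step 8 | tributyl(6-bromo-4,4-dimethoxy-2-methylidenehept-6-en-1-yl)stannane | CCCC[Sn](CCCC)(CCCC)CC(=C)CC(OC)(OC)CC(Br)=C
F4 | step 8 | free (8S)-C8 alcohol corresponding to 13 (C11 CH2, C5 OTBS) | C=C(C[C@H](O)[C@H]1CC(=O)O[C@@H]1CO[Si](C)(C)C(C)(C)C)CC(OC)(OC)CC(Br)=C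
F5 | step 9 | 13 with (E)-dimethylaminomethylidene on C11 | C=C(C[C@H](O[Si](C)(C)C)[C@H]1/C(=C\N(C)C)C(=O)O[C@@H]1CO[Si](C)(C)C(C)(C)C)CC(OC)(OC)CC(Br)=C
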